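The synthesis rests on cutting the side-chain bond C7′–C8′. This bond joins the acetoxy methine to the fully substituted carbinol carbon (CH3, OH, homoprenyl). The two atoms form an anti-1,2-diol, and a vinyl group on C8′ can stand in for the homoprenyl chain. In one operation, a γ-boryl-γ-methylallyl(diisopinocampheyl)borane, generated from a 1-methylallenyl boronate, adds to (E)-5-iodo-4-methylpent-4-enal and is then oxidised. This forms the bond and sets both stereocentres. Two B-alkyl Suzuki couplings then attach the masked naphthoquinone (rings A and B, built regiospecifically by Dötz benzannulation) and the isobutenyl terminus. Selective acetylation and oxidative demethylation finish the synthesis.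

Key step: step 6

Numbering used below:
- Ring B is C1(=O)–C2(CH3)=C3H–C4(=O).
- Ring A is C4a–C5–C6–C7–C8–C8a, and the side chain sits on C7.
- The side chain runs from C1′ (benzylic CH2) to C12′, with C7′ = CH(OAc) and C8′ = C(OH)(CH3).

Assumption: the γ-boryl allylborane carrying Ipc groups from (+)-α-pinene is taken to attack the aldehyde on the same face as the parent allyl and crotyl reagents. That face corresponds to (R) at C7′.

Step 1
Reactants: 1 but-2-yn-1-ol
Product: 2 but-2-yn-1-yl methyl carbonate
Conditions: ClCO2Me, pyridine, CH2Cl2, 0 °C → rt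
Reagents that add atoms: methyl chloroformate COC(=O)Cl
Why: O-acylation of a primary alcohol with a chloroformate (carbonate formation) is routine and installs the leaving group for the SN2′ borylation.

Step 2
Reactants: 2 but-2-yn-1-yl methyl carbonate, 3 bis(pinacolato)diboron
Product: 4 4,4,5,5-tetramethyl-2-(buta-2,3-dien-2-yl)-1,3,2-dioxaborolane (1-methylallenyl-Bpin)
Conditions: Cu(O-t-Bu) (5 mol %), Xantphos (5 mol %), THF, rt
Reagents that add atoms: none
Why: In this copper-catalysed γ-selective (SN2′) borylation of a propargylic carbonate, the Cu–Bpin species adds to the alkyne carbon remote from the carbonate, and β-elimination with loss of CO2 and methoxide should give the 1,1-disubstituted allenyl boronate.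

Step 3
Reactants: 5 (1R,5R)-(+)-α-pinene (two equivalents)
Product: 6 (−)-diisopinocampheylborane, (dIpc)2BH
Conditions: BH3·SMe2, THF, 0 °C, crystallisation in the presence of a slight excess of 5
Reagents that add atoms: borane–dimethyl sulfide C[S+](C)[BH3-]
Why: Syn hydroboration of two pinene molecules occurs from the face opposite the gem-dimethyl bridge, and equilibration and crystallisation with excess pinene should upgrade the optical purity of the reagent.

Step 4
Reactants: 7 pent-4-yn-1-ol
Product: 9 (E)-5-iodo-4-methylpent-4-en-1-ol, via alkenylalane 8 (not isolated)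
Conditions: AlMe3 (3 equiv), Cp2ZrCl2 (0.25 equiv), CH2Cl2, 0 °C → rt; I2, THF, −30 °C; aq. K2CO3
Reagents that add atoms: trimethylaluminium C[Al](C)C; iodine II
Why: In the Negishi zirconium-catalysed carboalumination, syn addition of Me–Al with aluminium at the terminus fixes the E geometry of the later C3′=C4′ bond, and iodinolysis proceeds with retention.

Step 5
Reactants: 9 (E)-5-iodo-4-methylpent-4-en-1-ol
Product: 10 (E)-5-iodo-4-methylpent-4-enal
Conditions: TEMPO (10 mol %), PhI(OAc)2, CH2Cl2, rt
Reagents that add atoms: none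
Why: The oxoammonium (TEMPO) oxidation of a primary alcohol stops at the aldehyde and leaves the alkenyl iodide untouched.

Step 6
Reactants: 4 1-methylallenyl-Bpin, 6 (dIpc)2BH, 10 (E)-5-iodo-4-methylpent-4-enal
Product: 14 (3S,4R,7E)-8-iodo-3,7-dimethylocta-1,7-diene-3,4-diol, via cis-boryl allylborane 11 (not isolated), via trans-boryl allylborane 12 (not isolated), via borinate adduct 13 (not isolated)
Conditions: 4 (1.3 equiv), 6 (1.25 equiv), toluene, 0 °C, then 65 °C; 10 (1.0 equiv), −78 °C; NaOH, H2O2, 0 °C → rt
Reagents that add atoms: hydrogen peroxide OO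
Why: Hydroboration of the CH2=C bond of allene 4 by 6 (B to CH2, H to the central carbon, approach past the methyl side) gives 11, and reversible 1,3-boratropic shifts on warming should drain it into 12, in which the bulkier Bpin group lies trans to CH2B(Ipc)2. Allylborane 12 then adds to aldehyde 10 through a closed chair-like Zimmerman–Traxler transition state with allylic transposition, which forms C7′–C8′ and gives 13, and H2O2 replaces the C8′–B bond by C8′–OH with retention. The closest known reaction type is the allene hydroboration/aldehyde allylboration sequence with γ-boryl allyl(diisopinocampheyl)boranes (Brown-type allylboration), an established entry to anti-1,2-diols including 2-methyl-substituted ones; no ring is closed. C8′ is controlled by the alkene geometry of 12 (Bpin equatorial and methyl axial in the chair, so that O7′ and the later O8′ end up anti), and C7′ by the Ipc groups from (+)-α-pinene, which select one aldehyde face and should give (R). The step needs complete geometric equilibration before the aldehyde is added, a single allyl transfer and an untouched alkenyl iodide: equilibration is separated in time from the addition, the tertiary allyl-Bpin unit of 13 is too hindered and too weakly Lewis acidic to react with the limiting aldehyde at −78 °C, and neither the borane nor basic peroxide attacks the C–I bond.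

Step 7
Reactants: 15 4-bromostyrene, 16 hexacarbonylchromium Cr(CO)6
Product: 19 pentacarbonyl[methoxy(4-vinylphenyl)carbene]chromium, (CO)5Cr=C(OMe)(C6H4-4-CH=CH2), via 4-vinylphenyllithium 17 (not isolated), via lithium acylchromate 18 (not isolated)
Conditions: n-BuLi, THF, −78 °C; Cr(CO)6, −78 °C → rt; Me3OBF4, CH2Cl2, rt
Reagents that add atoms: trimethyloxonium tetrafluoroborate C[O+](C)C.F[B-](F)(F)F
Why: In this Fischer carbene synthesis, Br–Li exchange at −78 °C should outrun addition to the styrene, the aryllithium adds to a CO ligand, and the Meerwein salt O-methylates the acylchromate.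

Step 8
Reactants: 19 carbene complex, 20 propyne
Product: 22 4-methoxy-2-methyl-7-vinylnaphthalen-1-ol, via tricarbonylchromium naphthol complex 21 (not isolated)
Conditions: propyne (excess), THF, 50 °C, sealed tube, BHT (trace); then air, MeCN, rt, brief
Reagents that add atoms: none
Why: In the Dötz benzannulation (alkyne insertion, CO insertion, electrocyclisation), the methyl-bearing alkyne carbon ends next to the CO-derived phenol carbon (C2 next to C1) and the para vinyl group ends at C7, so the 2,7-pattern of rings A and B is fixed without regioisomers.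

Step 9
Reactants: 22 4-methoxy-2-methyl-7-vinylnaphthalen-1-ol
Product: 23 1,4-dimethoxy-2-methyl-7-vinylnaphthalene
Conditions: MeI, K2CO3, acetone, reflux, N2
Reagents that add atoms: iodomethane CI
Why: Williamson O-methylation of the naphtholate gives an air-stable 1,4-dimethoxyarene that masks the quinone through the borane and palladium steps.

Step 10
Reactants: 23 1,4-dimethoxy-2-methyl-7-vinylnaphthalene, 24 9-borabicyclo[3.3.1]nonane (9-BBN), 14 iodo diol
Product: 26 (3S,4R,7E)-10-(5,8-dimethoxy-7-methylnaphthalen-2-yl)-3,7-dimethyldeca-1,7-diene-3,4-diol, via B-alkyl-9-BBN 25 (not isolated)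
Conditions: 23 (slight excess over 24), 9-BBN, THF, rt; then 14, Pd(dppf)Cl2 (5 mol %), AsPh3, Cs2CO3, DMF/H2O, rt
Reagents that add atoms: none
Why: Anti-Markovnikov hydroboration of the styrene is followed by a B-alkyl Suzuki–Miyaura coupling, in which the alkenyl iodide reacts at room temperature with retention of the E geometry while the vinyl carbinol and the free diol remain spectators.

Step 11
Reactants: 26 vinyl diol, 24 9-BBN, 27 1-bromo-2-methylprop-1-ene
Product: 29 (6S,7R,10E)-13-(5,8-dimethoxy-7-methylnaphthalen-2-yl)-2,6,10-trimethyltrideca-2,10-diene-6,7-diol, via B-alkyl-9-BBN diol 28 (not isolated)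
Conditions: 9-BBN (3.5 equiv, covers both OH groups), THF, rt → 45 °C; aq. K3PO4; 27, Pd(dppf)Cl2 (10 mol %), DMF, 50 °C
Reagents that add atoms: none
Why: 9-BBN is selective for the monosubstituted vinyl group over the trisubstituted C3′=C4′ alkene (as with linalool-type carbinols), and a B-alkyl Suzuki–Miyaura coupling with the alkenyl bromide turns the vinyl group into the homoprenyl chain without touching C7′ or C8′.

Step 12
Reactants: 29 diol
Product: 30 (6S,7R,10E)-13-(5,8-dimethoxy-7-methylnaphthalen-2-yl)-6-hydroxy-2,6,10-trimethyltrideca-2,10-dien-7-yl acetate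
Conditions: Ac2O (1.5 equiv), pyridine, DMAP (cat.), CH2Cl2, 0 °C → rt
Reagents that add atoms: acetic anhydride CC(=O)OC(C)=O
Why: DMAP-catalysed acylation should take the secondary C7′ hydroxyl and leave the hindered tertiary C8′ hydroxyl free, with no bond to a stereocentre broken.

Step 13
Reactants: 30 dimethoxynaphthalene acetate
Product: 31 chabrolonaphthoquinone B
Conditions: (NH4)2Ce(NO3)6 (2.5 equiv), MeCN/H2O, 0 °C, short reaction time
Reagents that add atoms: water O
Why: Oxidative demethylation of a 1,4-dimethoxyarene to the 1,4-quinone is fast at 0 °C and is routinely compatible with trisubstituted alkenes, esters and tertiary alcohols in prenylated quinone series.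

Compound list
1 | but-2-yn-1-ol | CC#CCO | starting material
2 | but-2-yn-1-yl methyl carbonate | CC#CCOC(=O)OC | intermediate
3 | bis(pinacolato)diboron | CC1(C)OB(OC1(C)C)B1OC(C)(C)C(C)(C)O1 | starting material
4 | 4,4,5,5-tetramethyl-2-(buta-2,3-dien-2-yl)-1,3,2-dioxaborolane | C=C=C(C)B1OC(C)(C)C(C)(C)O1 | intermediate
5 | (1R,5R)-(+)-α-pinene | CC1=CC[C@@H]2C[C@H]1C2(C)C | starting material
6 | (−)-diisopinocampheylborane, Ipc groups from (+)-α-pinene | [BH]([C@@H]1C[C@@H]2C[C@H]([C@H]1C)C2(C)C)[C@@H]1C[C@@H]2C[C@H]([C@H]1C)C2(C)C | intermediate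
7 | pent-4-yn-1-ol | C#CCCCO | starting material
8 | (E)-alkenyl(dimethyl)alane with O-AlMe2 alkoxide, Al cis to the new methyl | C[Al](C)/C=C(\C)CCCO[Al](C)C | intermediate
9 | (E)-5-iodo-4-methylpent-4-en-1-ol | OCCC/C(C)=C/I | intermediate
10 | (E)-5-iodo-4-methylpent-4-enal | O=CCC/C(C)=C/I | intermediate
11 | diisopinocampheyl[3-(pinacolboryl)but-2-enyl]borane, Bpin cis to CH2B (kinetic isomer) | B(C/C=C(/C)B1OC(C)(C)C(C)(C)O1)([C@@H]1C[C@@H]2C[C@H]([C@H]1C)C2(C)C)[C@@H]1C[C@@H]2C[C@H]([C@H]1C)C2(C)C | intermediate
12 | diisopinocampheyl[3-(pinacolboryl)but-2-enyl]borane, Bpin trans to CH2B (equilibrated isomer) | B(C/C=C(\C)B1OC(C)(C)C(C)(C)O1)([C@@H]1C[C@@H]2C[C@H]([C@H]1C)C2(C)C)[C@@H]1C[C@@H]2C[C@H]([C@H]1C)C2(C)C | intermediate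
13 | diisopinocampheylborinate of the C7′ alkoxide with Bpin on C8′, spatial arrangement as in 14 | B(O[C@H](CC/C(C)=C/I)[C@@](C)(B1OC(C)(C)C(C)(C)O1)C=C)([C@@H]1C[C@@H]2C[C@H]([C@H]1C)C2(C)C)[C@@H]1C[C@@H]2C[C@H]([C@H]1C)C2(C)C | intermediate
14 | (3S,4R,7E)-8-iodo-3,7-dimethylocta-1,7-diene-3,4-diol | O[C@H](CC/C(C)=C/I)[C@@](C)(O)C=C | intermediate
15 | 4-bromostyrene | C=Cc1ccc(Br)cc1 | starting material
16 | hexacarbonylchromium Cr(CO)6 | O=C=[Cr](=C=O)(=C=O)(=C=O)(=C=O)=C=O | starting material
17 | 4-vinylphenyllithium | [Li]c1ccc(C=C)cc1 | intermediate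
18 | lithium pentacarbonyl(4-vinylbenzoyl)chromate | [Li+].[O-]C(c1ccc(C=C)cc1)=[Cr](=C=O)(=C=O)(=C=O)(=C=O)=C=O | intermediate
19 | pentacarbonyl[methoxy(4-vinylphenyl)carbene]chromium | COC(c1ccc(C=C)cc1)=[Cr](=C=O)(=C=O)(=C=O)(=C=O)=C=O | intermediate
20 | propyne | CC#C | starting material
21 | tricarbonyl(η6-4-methoxy-2-methyl-7-vinylnaphthalen-1-ol)chromium | COc1cc(C)c(O)c2cc(C=C)ccc12.O=C=[Cr](=C=O)=C=O | intermediate
22 | 4-methoxy-2-methyl-7-vinylnaphthalen-1-ol | COc1cc(C)c(O)c2cc(C=C)ccc12 | intermediate
23 | 1,4-dimethoxy-2-methyl-7-vinylnaphthalene | COc1cc(C)c(OC)c2cc(C=C)ccc12 | intermediate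
24 | 9-borabicyclo[3.3.1]nonane | [H]B1C2CCCC1CCC2 | starting material
25 | 9-[2-(5,8-dimethoxy-7-methylnaphthalen-2-yl)ethyl]-9-borabicyclo[3.3.1]nonane | COc1cc(C)c(OC)c2cc(CCB3C4CCCC3CCC4)ccc12 | intermediate
26 | (3S,4R,7E)-10-(5,8-dimethoxy-7-methylnaphthalen-2-yl)-3,7-dimethyldeca-1,7-diene-3,4-diol | O[C@H](CC/C(C)=C/CCc1ccc2c(OC)cc(C)c(OC)c2c1)[C@@](C)(O)C=C | intermediate
27 | 1-bromo-2-methylprop-1-ene | CC(C)=CBr | starting material
28 | (3S,4R,7E)-1-(9-borabicyclo[3.3.1]nonan-9-yl)-10-(5,8-dimethoxy-7-methylnaphthalen-2-yl)-3,7-dimethyldec-7-ene-3,4-diol | O[C@H](CC/C(C)=C/CCc1ccc2c(OC)cc(C)c(OC)c2c1)[C@@](C)(O)CCB1C2CCCC1CCC2 | intermediate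
29 | (6S,7R,10E)-13-(5,8-dimethoxy-7-methylnaphthalen-2-yl)-2,6,10-trimethyltrideca-2,10-diene-6,7-diol | O[C@H](CC/C(C)=C/CCc1ccc2c(OC)cc(C)c(OC)c2c1)[C@@](C)(O)CCC=C(C)C | intermediate
30 | (6S,7R,10E)-13-(5,8-dimethoxy-7-methylnaphthalen-2-yl)-6-hydroxy-2,6,10-trimethyltrideca-2,10-dien-7-yl acetate | CC(=O)O[C@H](CC/C(C)=C/CCc1ccc2c(OC)cc(C)c(OC)c2c1)[C@@](C)(O)CCC=C(C)C | intermediate
31 | chabrolonaphthoquinone B, (6S,7R,10E)-6-hydroxy-2,6,10-trimethyl-13-(7-methyl-5,8-dioxo-5,8-dihydronaphthalen-2-yl)trideca-2,10-dien-7-yl acetate | CC(=O)O[C@H](CC/C(C)=C/CCc1ccc2c(c1)C(=O)C(C)=CC2=O)[C@@](C)(O)CCC=C(C)C | target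

Total step count: 13.

Longest linear sequence: 7 steps (7 → 9 → 10 → 14 → 26 → 29 → 30 → 31). The sequences from 1 and from 15 are equally long.

Steps most likely to fail

Step 6. Three processes would erode both the anti/syn purity and the enantiomeric purity:
- The allylborane geometry may not equilibrate fully.
- α-Pinene may be partly lost from boron at the equilibration temperature.
- Facial discrimination may be weak with the unbranched aldehyde.

The fallback sets out from aldehyde 10 and comes back at diol 14. Isopropenylmagnesium bromide (THF, −78 °C) adds to 10 and forms the same C7′–C8′ bond. This gives racemic (6E)-7-iodo-2,6-dimethylhepta-1,6-dien-3-ol F1. A Sharpless kinetic resolution follows (Ti(O-i-Pr)4, D-(−)-diisopropyl tartrate, t-BuOOH, 4 Å sieves, CH2Cl2, −20 °C). It should epoxidise only the (R)-alcohol and leave the (S)-alcohol behind. The product is the erythro epoxy alcohol (1R,4E)-5-iodo-4-methyl-1-[(2S)-2-methyloxiran-2-yl]pent-4-en-1-ol F2. Excess dimethylsulfonium methylide (Me3SI, n-BuLi, THF) then opens the CH2 terminus of the epoxide and loses dimethyl sulfide. This turns the oxirane CH2 into the vinyl group of 14.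

Step 8. The styrene unit may polymerise or be cyclopropanated by the carbene during heating. The electron-rich naphthol may also be over-oxidised during the air demetalation.

The fallback sets out from Cr(CO)6 16 and propyne 20 and comes back at 23. The vinyl group is put on only after the naphthalene has been built.
- 1,4-Dibromobenzene F3 is monolithiated (n-BuLi, THF, −78 °C), added to 16 and O-methylated (Me3OBF4) to the carbene complex (CO)5Cr=C(OMe)(C6H4-4-Br) F4.
- Benzannulation with 20 and demetalation give 7-bromo-4-methoxy-2-methylnaphthalen-1-ol F5.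
- Methylation (MeI, K2CO3) gives 7-bromo-1,4-dimethoxy-2-methylnaphthalene F6.
- A Suzuki–Miyaura vinylation with K[CH2=CHBF3] (PdCl2(dppf), Et3N, n-PrOH, reflux) gives 23.

Step 11. Several processes could starve the coupling:
- Hydroboration of the vinyl group next to the fully substituted C8′ may be slow.
- The diol may tie up the borane.
- Protodeboronation or β-hydride elimination may occur at palladium.

The fallback sets out from 26 and comes back at 29, and it replaces the palladium coupling by a boronate rearrangement. Iridium-catalysed hydroboration with pinacolborane ([Ir(cod)Cl]2, dppe, THF, rt; O-boryl groups hydrolysed on work-up) gives the primary boronate (3S,4R,7E)-10-(5,8-dimethoxy-7-methylnaphthalen-2-yl)-3,7-dimethyl-1-(4,4,5,5-tetramethyl-1,3,2-dioxaborolan-2-yl)dec-7-ene-3,4-diol F7. Excess 2-methylprop-1-enyllithium (from 27 and t-BuLi, THF, −78 °C) forms the ate complex. Iodine followed by NaOMe then triggers the Zweifel olefination (1,2-shift and anti elimination) to 29.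

Further compounds
F1 | step 6 | (6E)-7-iodo-2,6-dimethylhepta-1,6-dien-3-ol (racemic) | CC(=C)C(O)CC/C(C)=C/I
F2 | step 6 | (1R,4E)-5-iodo-4-methyl-1-[(2S)-2-methyloxiran-2-yl]pent-4-en-1-ol | O[C@H](CC/C(C)=C/I)[C@]1(C)CO1
F3 | step 8 | 1,4-dibromobenzene | Brc1ccc(Br)cc1
F4 | step 8 | pentacarbonyl[(4-bromophenyl)(methoxy)carbene]chromium | COC(c1ccc(Br)cc1)=[Cr](=C=O)(=C=O)(=C=O)(=C=O)=C=O
F5 | step 8 | 7-bromo-4-methoxy-2-methylnaphthalen-1-ol | COc1cc(C)c(O)c2cc(Br)ccc12
F6 | step 8 | 7-bromo-1,4-dimethoxy-2-methylnaphthalene | COc1cc(C)c(OC)c2cc(Br)ccc12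
F7 | step 11 | (3S,4R,7E)-10-(5,8-dimethoxy-7-methylnaphthalen-2-yl)-3,7-dimethyl-1-(4,4,5,5-tetramethyl-1,3,2-dioxaborolan-2-yl)dec-7-ene-3,4-diol | O[C@H](CC/C(C)=C/CCc1ccc2c(OC)cc(C)c(OC)c2c1)[C@@](C)(O)CCB1OC(C)(C)C(C)(C)O1
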